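**Strategy.** The decalin is numbered as an eremophilane (ring A: C1–C5, C10; ring B: C5–C10). Ring A hides the retron of a 3-methylenecyclohexanol (C2 carbinol, C4 methyl) beside the quaternary ring-fusion carbon C5. Both rings are therefore closed in one operation from an acyclic (2E,5Z)-trienal: under Me2AlCl the enal first serves as C=C enophile toward a tetrasubstituted alkene (C5–C10 bond, ring B, quaternary C5), then its freed aldehyde serves as C=O enophile toward the isopropenyl group just created (C2–C3 bond, ring A, axial C2 hydroxyl). One silyloxy stereocentre (C9) steers C5, C10 and C2. The C7 isopropenyl group enters late by trans-diaxial epoxide opening.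

Key step: step 7

Remarks.
- Locants: in the acyclic precursors the aldehyde (acetal) carbon is the future C2, the E-alkene is C1=C10, the carbinol carbon is C9, the alkyne/Z-alkene is C8–C7, the CH2 is C6 and the tetrasubstituted alkene is C5=C4. C14 is the methyl on C5; C3 and C15 are the two methyls on C4. Bicyclic compounds are named as decalins with these locants; β is the face of the C5 methyl, α the opposite face.
- Assumption: the (R,R)-ligand in step 3 is taken to give the (S)-carbinol 7; if the sense proves opposite, the (S,S)-ligand is used and nothing else changes.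

**Step 1**
Reactants: 1 2,3-dimethylbuta-1,3-diene
Product: 2 1-bromo-2,3-dimethylbut-2-ene
Conditions: HBr (33% in AcOH, 1.0 equiv), 0 °C
Reagents that add atoms: hydrogen bromide, Br
Why: Protonation of the diene gives a tertiary allyl cation and bromide capture under thermodynamic control should give the primary allylic bromide with the tetrasubstituted alkene (1,4-hydrobromination of a 1,3-diene, as in the isoprene to prenyl bromide conversion).

**Step 2**
Reactants: 2 1-bromo-2,3-dimethylbut-2-ene; 3 ethynylmagnesium bromide
Product: 4 4,5-dimethylhex-4-en-1-yne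
Conditions: HC≡CMgBr (0.5 M in THF, 3 equiv), CuCl (5 mol%), THF, 0 → 40 °C
Reagents that add atoms: none
Why: Copper-catalysed coupling of an alkynyl Grignard reagent with an allylic bromide should occur at the unhindered primary carbon, since attack at the other allyl terminus would build a quaternary carbon, and the excess of 3 suppresses double allylation.

**Step 3**
Reactants: 4 4,5-dimethylhex-4-en-1-yne; 5 (2E)-4,4-dimethoxybut-2-enal
Product: 7 (2E,4S)-1,1-dimethoxy-8,9-dimethyldeca-2,8-dien-5-yn-4-ol, via alkynylmethylzinc 6 (not isolated)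
Conditions: 4 (3 equiv), Me2Zn (3 equiv), (R,R)-ProPhenol [2,6-bis{[(R)-2-(hydroxydiphenylmethyl)pyrrolidin-1-yl]methyl}-4-methylphenol] (20 mol%), Ph3P=O (40 mol%), toluene, 0 → 4 °C
Reagents that add atoms: none
Why: Zinc–ProPhenol asymmetric alkynylation of an α,β-unsaturated aldehyde, in which the dinuclear zinc complex binds the aldehyde and alkynylzinc 6 and transfers the alkynyl group to one carbonyl face, sets C9, the only stereocentre carried into the key step.

**Step 4**
Reactants: 7 (2E,4S)-1,1-dimethoxy-8,9-dimethyldeca-2,8-dien-5-yn-4-ol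
Product: 8 tert-butyl{[(2E,4S)-1,1-dimethoxy-8,9-dimethyldeca-2,8-dien-5-yn-4-yl]oxy}dimethylsilane
Conditions: TBSCl (1.2 equiv), imidazole (2.5 equiv), DMF, 0 °C → rt
Reagents that add atoms: tert-butyldimethylsilyl chloride, CC(C)(C)[Si](C)(C)Cl
Why: Standard silylation of a secondary alcohol gives the bulky, non-chelating ether that later prevents aluminium alkoxide formation and hydride transfer at the doubly allylic C9 and serves as the stereocontrol element.

**Step 5**
Reactants: 8 tert-butyl{[(2E,4S)-1,1-dimethoxy-8,9-dimethyldeca-2,8-dien-5-yn-4-yl]oxy}dimethylsilane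
Product: 9 tert-butyl{[(2E,4R,5Z)-1,1-dimethoxy-8,9-dimethyldeca-2,5,8-trien-4-yl]oxy}dimethylsilane
Conditions: H2 (1 atm), Pd/CaCO3 poisoned with Pb(OAc)2 (Lindlar catalyst), quinoline, EtOAc, rt
Reagents that add atoms: none
Why: Lindlar semihydrogenation adds H2 syn to the alkyne to give the Z-alkene that later lets C5 reach C10, while the tetrasubstituted and the E-disubstituted alkenes are not reduced by the poisoned catalyst (the descriptor changes from S to R only through the priority change).

**Step 6**
Reactants: 9 tert-butyl{[(2E,4R,5Z)-1,1-dimethoxy-8,9-dimethyldeca-2,5,8-trien-4-yl]oxy}dimethylsilane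
Product: 10 (2E,4R,5Z)-4-[(tert-butyldimethylsilyl)oxy]-8,9-dimethyldeca-2,5,8-trienal
Conditions: PPTS (10 mol%), acetone/H2O (10:1), rt
Reagents that add atoms: water, O
Why: Mild acid hydrolysis of a conjugated dimethyl acetal, which is far more labile than the secondary silyl ether, should release the E-enal without touching the Z-alkene.

**Step 7**
Reactants: 10 (2E,4R,5Z)-4-[(tert-butyldimethylsilyl)oxy]-8,9-dimethyldeca-2,5,8-trienal
Product: 12 9α-(tert-butyldimethylsilyloxy)-5β-methyl-4-methylidene-10αH-decal-7-en-2α-ol (2R,5S,9R,10R), via monocyclic aldehyde 11 (not isolated)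
Conditions: Me2AlCl (1.0 M in hexanes, 2.2 equiv), CH2Cl2, −78 → −20 °C; aq. KNaC4H4O6 work-up
Reagents that add atoms: none
Why: Me2AlCl activates the enal, and the tetrasubstituted alkene adds through C5 to C10 in a Lewis-acid conjugate ene reaction (6-membered closure of ring B in which both reacting π bonds stay exocyclic to the new ring) with transfer of hydrogen from a C4 methyl to C1, which sets free aldehyde 11 and a new isopropenyl group on C5; the aluminium-bound aldehyde then closes ring A by a type 2 intramolecular carbonyl-ene reaction (6-membered closure, C3 to C2, hydrogen from C15 to oxygen, alkene moved to C4=C15). The closest known reaction type is the sequential ene annulation of alkenes with acrolein under Me2AlCl, with its first stage made intramolecular here. C10 and C5 are set in a chair-like transition state in which the C9 silyloxy group is pseudo-equatorial and anti to the forming bond (Felkin–Anh), the enal is equatorial with C9–H eclipsing C10=C1, and allylic 1,3-strain inside the tetrasubstituted alkene holds the isopropylidene carbon C4 equatorial and the C5 methyl axial, so that OSi and CH2CHO end up trans and the C5 methyl and C10–H trans-diaxial, which fixes the trans ring fusion. C2 is set by the bicyclic chair transition state of the type 2 ene reaction, in which hydrogen transfer is only possible with an axial C–O bond, so the 2α (axial) alcohol is expected. The step needs site selectivity for 6-membered conjugate attack over attack at the aldehyde carbon (an 8-membered ring, not competitive) and over a hetero-Diels–Alder adduct (reversible under the Lewis acid), and it needs the doubly allylic silyl ether to survive, which the low temperature and the proton-scavenging methyl groups of Me2AlCl should secure.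

**Step 8**
Reactants: 12 9α-(tert-butyldimethylsilyloxy)-5β-methyl-4-methylidene-10αH-decal-7-en-2α-ol
Product: 13 5β-methyl-4-methylidene-10αH-decal-7-ene-2α,9α-diol (2R,5S,9R,10R)
Conditions: Bu4NF (1.0 M in THF, 1.5 equiv), THF, 0 °C → rt
Reagents that add atoms: none
Why: Fluoride-mediated cleavage of the silyl ether frees the allylic C9 hydroxyl that directs the next step.

**Step 9**
Reactants: 13 5β-methyl-4-methylidene-10αH-decal-7-ene-2α,9α-diol
Product: 14 7α,8α-epoxy-5β-methyl-4-methylidene-10αH-decalin-2α,9α-diol (2R,5S,7R,8S,9S,10R)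
Conditions: VO(acac)2 (3 mol%), t-BuOOH (5.5 M in decane, 1.1 equiv), CH2Cl2, 0 °C
Reagents that add atoms: tert-butyl hydroperoxide, CC(C)(C)OO
Why: Vanadium-catalysed hydroxyl-directed epoxidation (Sharpless–Michaelson) should deliver oxygen to C7=C8 syn to the allylic 9α-hydroxyl, which is also the face opposite the axial C5 methyl, and allylic alcohols react much faster than the homoallylic C2–OH/C4=C15 pair, so the exocyclic alkene is kept.

**Step 10**
Reactants: 14 7α,8α-epoxy-5β-methyl-4-methylidene-10αH-decalin-2α,9α-diol
Product: 15 7α,8α-epoxy-4β,5β-dimethyl-10αH-decalin-2α,9α-diol (2S,4S,5R,7R,8S,9S,10R)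
Conditions: H2 (1 atm), [Ir(cod)(PCy3)(py)]PF6 (5 mol%), CH2Cl2, rt
Reagents that add atoms: none
Why: In this hydroxyl-directed hydrogenation the iridium catalyst bound to the axial 2α-hydroxyl should deliver H2 to the α face of the exocyclic alkene, so the C15 methyl becomes equatorial (4β), cis to the C5 methyl and trans to the C2 hydroxyl.

**Step 11**
Reactants: 15 7α,8α-epoxy-4β,5β-dimethyl-10αH-decalin-2α,9α-diol; 16 isopropenylmagnesium bromide
Product: 17 4β,5β-dimethyl-7β-(prop-1-en-2-yl)-10αH-decalin-2α,8α,9α-triol (2S,4S,5R,7R,8R,9S,10R)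
Conditions: 16 (0.5 M in THF, 6 equiv), CuI (30 mol%), THF, −30 °C → rt; aq. NH4Cl
Reagents that add atoms: none
Why: Copper-catalysed Grignard opening of the epoxide should follow the Fürst–Plattner rule (trans-diaxial opening) and the preference of 2,3-epoxy alcohols for attack at the carbon remote from the hydroxyl, so isopropenyl enters at C7 from the β face with inversion and leaves the axial 8α-hydroxyl cis to the 9α-hydroxyl.

**Step 12**
Reactants: 18 (2E)-3-methylpent-2-enoic acid
Product: 19 (2E)-3-methylpent-2-enoyl chloride
Conditions: (COCl)2 (1.2 equiv), DMF (cat.), CH2Cl2, 0 °C → rt; evaporation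
Reagents that add atoms: oxalyl chloride, O=C(Cl)C(=O)Cl
Why: Standard conversion of a carboxylic acid into its chloride through the chloroiminium species from oxalyl chloride and DMF, without base, so the E-configured trisubstituted alkene is not isomerised.

**Step 13**
Reactants: 17 4β,5β-dimethyl-7β-(prop-1-en-2-yl)-10αH-decalin-2α,8α,9α-triol; 19 (2E)-3-methylpent-2-enoyl chloride
Product: 21 2α,8α-dihydroxy-4β,5β-dimethyl-7β-(prop-1-en-2-yl)-10αH-decalin-9α-yl (2E)-3-methylpent-2-enoate (2S,4S,5R,7R,8R,9S,10R; the target), via 8,9-O-dibutylstannylene acetal 20 (not isolated)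
Conditions: Bu2SnO (1.1 equiv), toluene, reflux (azeotropic removal of water); then 19 (1.1 equiv), toluene, 0 °C → rt
Reagents that add atoms: none
Why: Dibutylstannylene acetal formation is confined to the cis-8,9-diol and activates its equatorial oxygen (O9), so acylation without amine base should give the 9-ester and leave the axial 8- and 2-hydroxyls free (regioselective stannylene acylation as used in carbohydrate chemistry).

**Compound list**
1 | 2,3-dimethylbuta-1,3-diene | C=C(C)C(C)=C | starting material
2 | 1-bromo-2,3-dimethylbut-2-ene | CC(C)=C(C)CBr | intermediate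
3 | ethynylmagnesium bromide | C#C[Mg]Br | starting material
4 | 4,5-dimethylhex-4-en-1-yne | CC(C)=C(C)CC#C | intermediate
5 | (2E)-4,4-dimethoxybut-2-enal | COC(OC)/C=C/C=O | starting material
6 | (4,5-dimethylhex-4-en-1-yn-1-yl)(methyl)zinc | CC(C)=C(C)CC#C[Zn]C | intermediate (not isolated)
7 | (2E,4S)-1,1-dimethoxy-8,9-dimethyldeca-2,8-dien-5-yn-4-ol | CC(C)=C(C)CC#C[C@@H](O)/C=C/C(OC)OC | intermediate
8 | tert-butyl{[(2E,4S)-1,1-dimethoxy-8,9-dimethyldeca-2,8-dien-5-yn-4-yl]oxy}dimethylsilane | CC(C)=C(C)CC#C[C@@H](O[Si](C)(C)C(C)(C)C)/C=C/C(OC)OC | intermediate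
9 | tert-butyl{[(2E,4R,5Z)-1,1-dimethoxy-8,9-dimethyldeca-2,5,8-trien-4-yl]oxy}dimethylsilane | CC(C)=C(C)C/C=C\[C@@H](O[Si](C)(C)C(C)(C)C)/C=C/C(OC)OC | intermediate
10 | (2E,4R,5Z)-4-[(tert-butyldimethylsilyl)oxy]-8,9-dimethyldeca-2,5,8-trienal | CC(C)=C(C)C/C=C\[C@@H](O[Si](C)(C)C(C)(C)C)/C=C/C=O | intermediate
11 | 2-[(1R,2R,6S)-2-[(tert-butyldimethylsilyl)oxy]-6-methyl-6-(prop-1-en-2-yl)cyclohex-3-en-1-yl]acetaldehyde | CC(C)(C)[Si](C)(C)O[C@@H]1C=CC[C@](C)(C(C)=C)[C@H]1CC=O | intermediate (not isolated)
12 | 9α-(tert-butyldimethylsilyloxy)-5β-methyl-4-methylidene-10αH-decal-7-en-2α-ol (2R,5S,9R,10R) | CC(C)(C)[Si](C)(C)O[C@@H]1C=CC[C@]2(C)C(=C)C[C@H](O)C[C@@H]12 | intermediate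
13 | 5β-methyl-4-methylidene-10αH-decal-7-ene-2α,9α-diol (2R,5S,9R,10R) | O[C@@H]1C=CC[C@]2(C)C(=C)C[C@H](O)C[C@@H]12 | intermediate
14 | 7α,8α-epoxy-5β-methyl-4-methylidene-10αH-decalin-2α,9α-diol (2R,5S,7R,8S,9S,10R) | O[C@@H]1[C@@H]2O[C@@H]2C[C@]3(C)C(=C)C[C@H](O)C[C@@H]13 | intermediate
15 | 7α,8α-epoxy-4β,5β-dimethyl-10αH-decalin-2α,9α-diol (2S,4S,5R,7R,8S,9S,10R) | O[C@@H]1[C@@H]2O[C@@H]2C[C@]3(C)[C@@H](C)C[C@H](O)C[C@@H]13 | intermediate
16 | isopropenylmagnesium bromide | CC(=C)[Mg]Br | starting material
17 | 4β,5β-dimethyl-7β-(prop-1-en-2-yl)-10αH-decalin-2α,8α,9α-triol (2S,4S,5R,7R,8R,9S,10R) | C=C(C)[C@H]1C[C@]2(C)[C@@H](C)C[C@H](O)C[C@H]2[C@H](O)[C@@H]1O | intermediate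
18 | (2E)-3-methylpent-2-enoic acid | CC/C(C)=C/C(=O)O | starting material
19 | (2E)-3-methylpent-2-enoyl chloride | CC/C(C)=C/C(=O)Cl | intermediate
20 | 8,9-O-dibutylstannylene acetal of triol 17 | C=C(C)[C@H]1C[C@]2(C)[C@@H](C)C[C@H](O)C[C@H]2[C@@H]3O[Sn](CCCC)(CCCC)O[C@H]13 | intermediate (not isolated)
21 | 2α,8α-dihydroxy-4β,5β-dimethyl-7β-(prop-1-en-2-yl)-10αH-decalin-9α-yl (2E)-3-methylpent-2-enoate (2S,4S,5R,7R,8R,9S,10R) | C=C(C)[C@H]1C[C@]2(C)[C@@H](C)C[C@H](O)C[C@H]2[C@H](OC(=O)/C=C(\C)CC)[C@@H]1O | target

**Step count.** Total: 13 steps. Longest linear sequence: 12 steps (steps 1–11 and 13; step 12 is a one-step side branch).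

**Steps most likely to fail**

Step 7. The conjugate ene reaction of a simple enal may be slow, so that ionisation or hydride loss at the doubly allylic silyl ether competes. Facial selectivity at C5/C10 in the first ring closure may also be poor. The fallback separates the two ring closures and starts the first one from a far stronger electrophile. It sets out from acetal 9: Me3SiOSO2CF3 (1.1 equiv) with 2,6-di-tert-butyl-4-methylpyridine in CH2Cl2 at −78 °C should ionise the allylic acetal to a methoxyallyl cation, which the tetrasubstituted alkene attacks at C10; proton loss from a C4 methyl then gives the methyl enol ether of the monocyclic aldehyde F1. Hydrolysis with aqueous oxalic acid in THF would give aldehyde 11, now isolated and freed of any C5/C10 diastereomer by chromatography. The type 2 carbonyl-ene closure with Me2AlCl in CH2Cl2 at −78 °C then returns to the route at 12.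

Step 11. Axial attack at C7 is syn to the axial C5 methyl, so the opening may be slow, and bromide from the Grignard reagent may open the epoxide instead to a bromohydrin. The fallback uses a small linear carbon nucleophile and builds the isopropenyl group afterwards. It sets out from 15: LiC≡CH·H2NCH2CH2NH2 in DMSO at rt should give the trans-diaxial product, the 7β-ethynyl-2α,8α,9α-triol F2. Zirconium-catalysed carboalumination (Me3Al in excess, Cp2ZrCl2, CH2Cl2, then water) adds methyl to the internal alkyne carbon and, after protonolysis, gives the isopropenyl group, returning to the route at 17.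

Step 9. The homoallylic axial C2 hydroxyl may direct some epoxidation to the exocyclic alkene, and the allylic alcohol may be oxidised to the enone. The fallback removes the exocyclic alkene before any epoxidation. It sets out from 12: hydroxyl-directed hydrogenation with [Rh(nbd)(dppb)]BF4 and H2 (15 atm) in CH2Cl2 should reduce only the alkene next to the free C2 hydroxyl and give the 4β-methyl silyl ether F3. Bu4NF in THF would then give the allylic diol F4. Epoxidation with mCPBA (NaHCO3, CH2Cl2, 0 °C), syn to the 9α-hydroxyl and on the face opposite the C5 methyl, returns to the route at 15.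

**Further compounds**
F1 | step 7 | tert-butyl{[(1R,5S,6R)-6-[(E)-2-methoxyethenyl]-5-methyl-5-(prop-1-en-2-yl)cyclohex-2-en-1-yl]oxy}dimethylsilane (E/Z mixture expected, E drawn) | CC(C)(C)[Si](C)(C)O[C@@H]1C=CC[C@](C)(C(C)=C)[C@H]1/C=C/OC
F2 | step 11 | 7β-ethynyl-4β,5β-dimethyl-10αH-decalin-2α,8α,9α-triol | C#C[C@H]1C[C@]2(C)[C@@H](C)C[C@H](O)C[C@H]2[C@H](O)[C@@H]1O
F3 | step 9 | 9α-(tert-butyldimethylsilyloxy)-4β,5β-dimethyl-10αH-decal-7-en-2α-ol | CC(C)(C)[Si](C)(C)O[C@@H]1C=CC[C@]2(C)[C@@H](C)C[C@H](O)C[C@@H]12
F4 | step 9 | 4β,5β-dimethyl-10αH-decal-7-ene-2α,9α-diol | O[C@@H]1C=CC[C@]2(C)[C@@H](C)C[C@H](O)C[C@@H]12
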